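**Strategy.** Ring A (C1–C5, C10; eudesmane numbering) is a methylenecyclohexane in which the 2-methylidenepropane-1,3-diyl unit C3–C4(=C15)–C5 is bonded at both ends to the α-carbons, C2 and C10, of a C1 carbonyl. Everything rests on cutting C2–C3 and C5–C10 together: a palladium-catalysed double allylic alkylation ([3+3] annulation) of an acyclic methyl ketone bearing a 2-alkylidenepropane-1,3-diyl diacetate closes ring B and ring A in one operation, creates the quaternary C10 and C5, and leaves the C4=C15 methylene. C7 and C8 are set beforehand on the open chain; C1 reduction, C3 hydroxylation and Mitsunobu esterification finish the molecule.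

Key step: step 8

Remark: eudesmane numbering is used throughout (ring A = C1–C5, C10; ring B = C5–C10; C14 = methyl on C10; C15 = methylene carbon on C4; isopropyl on C7). All eudesmane names imply 5α-H, 7β-isopropyl and 10β-methyl. Compounds 1, 2, 5, 12 and 18 are taken as commercially available.

**Step 1**
Reactants: 1 (4R)-4-benzyl-3-(3-methylbutanoyl)-1,3-oxazolidin-2-one; 2 allyl bromide
Product: 3 (4R)-4-benzyl-3-[(2R)-2-(propan-2-yl)pent-4-enoyl]-1,3-oxazolidin-2-one
Conditions: NaHMDS, THF, −78 °C; then 2, −78 → −40 °C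
Reagents that add atoms: allyl bromide (2), C=CCBr
Why: Evans asymmetric alkylation: the chelated Z-sodium enolate of the imide is allylated on the face opposite the benzyl group, which sets C7 (R).

**Step 2**
Reactants: 3 (4R)-4-benzyl-3-[(2R)-2-(propan-2-yl)pent-4-enoyl]-1,3-oxazolidin-2-one
Product: 4 S-ethyl (2R)-2-(propan-2-yl)pent-4-enethioate
Conditions: EtSH, n-BuLi, THF, 0 → 25 °C; aq NH4Cl work-up
Reagents that add atoms: ethanethiol, CCS
Why: Nucleophilic acyl substitution by lithium ethanethiolate (from ethanethiol and n-butyllithium) at the exocyclic imide carbonyl, the thiolate cleavage of an Evans imide, should give the thioester without epimerising C7 and releases the auxiliary for reuse.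

**Step 3**
Reactants: 4 S-ethyl (2R)-2-(propan-2-yl)pent-4-enethioate; 5 methyl 3-bromo-2-methylpropanoate (racemic)
Product: 7 methyl (5R)-2-methyl-4-oxo-5-(propan-2-yl)oct-7-enoate (both C2 epimers), via organozinc bromide 6 (not isolated)
Conditions: Zn dust, LiCl, THF, 40 °C (5 → 6); then 4, PdCl2(PPh3)2 (5 mol %), toluene/THF, 25 °C
Reagents that add atoms: methyl 3-bromo-2-methylpropanoate (5), COC(=O)C(C)CBr; zinc, [Zn]; (3-methoxy-2-methyl-3-oxopropyl)zinc bromide (6), COC(=O)C(C)C[Zn]Br
Why: Zinc inserts into the primary C–Br bond of 5 to give 6 in the flask, and the Fukuyama coupling (palladium-catalysed ketone synthesis from a thioester and an alkylzinc halide) then runs under neutral conditions that should spare the alkene, the ester and the enolisable C7 centre; the methyl-bearing carbon (future C10) comes as both epimers, which is harmless because it is re-created in step 8.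

**Step 4**
Reactants: 7 methyl (5R)-2-methyl-4-oxo-5-(propan-2-yl)oct-7-enoate
Product: 9 (5S)-3-methyl-5-[(3R)-2-methylhex-5-en-3-yl]oxolan-2-one, via hydroxy ester 8 (not isolated)
Conditions: (R)-2-methyl-CBS-oxazaborolidine (0.2 equiv), catecholborane, toluene, −78 °C; then p-TsOH (cat.), CH2Cl2, 25 °C
Reagents that add atoms: none
Why: In the Corey–Bakshi–Shibata reduction the (R)-catalyst should deliver hydride with the branched C7 side as the large group, setting C8 as S (the Felkin–Anh preference of the C7 centre points the same way), and the γ-hydroxy ester then lactonises under acid.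

**Step 5**
Reactants: 9 (5S)-3-methyl-5-[(3R)-2-methylhex-5-en-3-yl]oxolan-2-one
Product: 10 (5S,6R)-5-hydroxy-3-methyl-6-(propan-2-yl)non-8-en-2-one (in equilibrium with its lactol)
Conditions: MeLi (1.05 equiv), THF, −78 °C; NH4Cl quench at −78 °C
Reagents that add atoms: methyllithium, [Li]C
Why: Addition of one equivalent of methyllithium to a γ-lactone stops at the lithium hemiketal alkoxide at −78 °C, which collapses on work-up to the methyl ketone, so over-addition should be avoided.

**Step 6**
Reactants: 10 (5S,6R)-5-hydroxy-3-methyl-6-(propan-2-yl)non-8-en-2-one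
Product: 11 (5S,6R)-5-[tert-butyl(dimethyl)silyloxy]-3-methyl-6-(propan-2-yl)non-8-en-2-one
Conditions: TBSCl, imidazole, DMAP (cat.), DMF, 40 °C
Reagents that add atoms: tert-butyl(chloro)dimethylsilane, CC(C)(C)[Si](C)(C)Cl
Why: Silyl ether formation drains the lactol equilibrium through the open-chain secondary alcohol, protecting O8 and locking the methyl ketone in its open form.

**Step 7**
Reactants: 11 (5S,6R)-5-[tert-butyl(dimethyl)silyloxy]-3-methyl-6-(propan-2-yl)non-8-en-2-one; 12 2-methylidenepropane-1,3-diyl diacetate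
Product: 13 2-[(3R,4S)-4-[tert-butyl(dimethyl)silyloxy]-6-methyl-7-oxo-3-(propan-2-yl)octylidene]propane-1,3-diyl diacetate
Conditions: second-generation Hoveyda–Grubbs catalyst (10 mol %), 12 (5 equiv), toluene, 80 °C
Reagents that add atoms: 2-methylidenepropane-1,3-diyl diacetate (12), CC(=O)OCC(=C)COC(C)=O
Why: Olefin cross-metathesis of the terminal alkene with an excess of the symmetrical 1,1-disubstituted partner should give the trisubstituted alkene, and because the two acetoxymethyl arms are identical no E/Z isomers can arise.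

**Step 8**
Reactants: 13 2-[(3R,4S)-4-[tert-butyl(dimethyl)silyloxy]-6-methyl-7-oxo-3-(propan-2-yl)octylidene]propane-1,3-diyl diacetate
Product: 15 8α-[tert-butyl(dimethyl)silyloxy]eudesm-4(15)-en-1-one, via monocyclic keto allylic acetate 14 (not isolated)
Conditions: Pd(PPh3)4 (10 mol %), NaH (2.5 equiv), t-BuOH (0.2 equiv), THF (0.01 M), 25 → 60 °C
Reagents that add atoms: none
Why: Zerovalent palladium ionises one acetoxymethyl arm of 13 to a π-allyl complex; under equilibrating base only the C10 enolate can reach it through a six-membered transition state (the C2 enolate would need an 8- or 10-membered ring), so C10 attacks the substituted terminus C5 to give 14, whose remaining allylic acetate ionises to a π-allyl with two equivalent CH2 termini that is captured by the C2 enolate, the only enolate 14 can still form. The closest known reaction is the palladium-catalysed α,α′-annulation of ketone enolates or enamines with 2-methylidenepropane-1,3-diyl diesters, a double Tsuji–Trost alkylation. Ring B closes in a 6-exo mode (the allyl unit stays outside the ring) and ring A in a 6-endo mode with respect to the allyl unit (its central carbon C4 becomes a ring atom and C15 remains as the exocyclic methylene). C5 and C10 are both set in the first closure through a chair-like transition state in which the C7 isopropyl, the C8 silyloxy group, the palladium-bound allyl unit on C5 and the enolate carbon C1 are equatorial and only the small C14 methyl is axial; this should give 5α-H and 10β-methyl, the trans-diequatorial C1/C4 arms that then close to the trans-decalin. The step needs C- over O-allylation, intramolecular over intermolecular capture and this diastereoselection; the soft π-allyl electrophile, high dilution and the preset C7/C8 centres are relied on for these, and the symmetry of the bis(acetoxymethyl)alkene removes any regiochemical issue in both ionisations.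

**Step 9**
Reactants: 15 8α-[tert-butyl(dimethyl)silyloxy]eudesm-4(15)-en-1-one
Product: 16 8α-[tert-butyl(dimethyl)silyloxy]eudesm-4(15)-en-1β-ol
Conditions: NaBH4, MeOH, −20 → 0 °C; aq NH4Cl work-up
Reagents that add atoms: none
Why: Hydride reduction with NaBH4 should occur by axial attack on the C1 carbonyl from the α face, away from the axial C14 methyl, giving the equatorial 1β-alcohol as in the reduction of the saturated carbonyl of the Wieland–Miescher ketone.

**Step 10**
Reactants: 16 8α-[tert-butyl(dimethyl)silyloxy]eudesm-4(15)-en-1β-ol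
Product: 17 8α-[tert-butyl(dimethyl)silyloxy]eudesm-4(15)-ene-1β,3α-diol
Conditions: SeO2 (0.5 equiv), t-BuOOH (3 equiv), CH2Cl2, 0 → 25 °C
Reagents that add atoms: selenium dioxide, O=[Se]=O; tert-butyl hydroperoxide, CC(C)(C)OO
Why: Selenium dioxide allylic hydroxylation (ene reaction at C15, then [2,3]-sigmatropic shift, with the hydroperoxide as terminal oxidant) should oxidise the ring methylene C3 in preference to the hindered ring-fusion methine C5 and deliver oxygen axially on the α face, giving the axial 3α-alcohol with the C4=C15 bond restored.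

**Step 11**
Reactants: 18 (E)-caffeic acid
Product: 20 (2E)-3-{3,4-bis[tert-butyl(dimethyl)silyloxy]phenyl}prop-2-enoic acid, via tris-silyl caffeate 19 (not isolated)
Conditions: TBSCl (3.5 equiv), imidazole, DMF, 25 °C; then AcOH/THF/H2O, 25 °C
Reagents that add atoms: tert-butyl(chloro)dimethylsilane, CC(C)(C)[Si](C)(C)Cl
Why: Exhaustive silylation followed by selective hydrolysis of the labile silyl ester leaves the two phenols masked and the acid free for coupling.

**Step 12**
Reactants: 17 8α-[tert-butyl(dimethyl)silyloxy]eudesm-4(15)-ene-1β,3α-diol; 20 (2E)-3-{3,4-bis[tert-butyl(dimethyl)silyloxy]phenyl}prop-2-enoic acid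
Product: 21 8α-[tert-butyl(dimethyl)silyloxy]-1β-hydroxyeudesm-4(15)-en-3β-yl (2E)-3-{3,4-bis[tert-butyl(dimethyl)silyloxy]phenyl}prop-2-enoate
Conditions: PPh3, DIAD, THF/toluene, 0 → 25 °C
Reagents that add atoms: acid 20, OC(=O)/C=C/c1ccc(O[Si](C)(C)C(C)(C)C)c(O[Si](C)(C)C(C)(C)C)c1
Why: In the Mitsunobu reaction the less hindered allylic 3α-hydroxyl is activated as its oxyphosphonium ion and displaced by the carboxylate with inversion, which sets C3 as the equatorial 3β-ester, while the neopentyl-type 1β-hydroxyl next to the quaternary C10 should stay untouched.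

**Step 13**
Reactants: 21 8α-[tert-butyl(dimethyl)silyloxy]-1β-hydroxyeudesm-4(15)-en-3β-yl (2E)-3-{3,4-bis[tert-butyl(dimethyl)silyloxy]phenyl}prop-2-enoate
Product: 22 1β,8α-dihydroxyeudesm-4(15)-en-3β-yl (2E)-3-(3,4-dihydroxyphenyl)prop-2-enoate (CNP0264533.1; 1R,3S,5S,7R,8S,10R)
Conditions: HF·pyridine, pyridine/THF, 0 → 25 °C
Reagents that add atoms: none
Why: Fluoride-driven cleavage of the two aryl and one secondary alkyl silyl ethers under buffered acidic conditions should leave the allylic ester, the catechol and the exocyclic alkene intact and avoids base-induced acyl migration to O1.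

**Compound list**
1 | (4R)-4-benzyl-3-(3-methylbutanoyl)-1,3-oxazolidin-2-one | O=C1OC[C@@H](Cc2ccccc2)N1C(=O)CC(C)C | starting material
2 | allyl bromide | C=CCBr | starting material
3 | (4R)-4-benzyl-3-[(2R)-2-(propan-2-yl)pent-4-enoyl]-1,3-oxazolidin-2-one | O=C1OC[C@@H](Cc2ccccc2)N1C(=O)[C@@H](C(C)C)CC=C | intermediate
4 | S-ethyl (2R)-2-(propan-2-yl)pent-4-enethioate | CCSC(=O)[C@@H](C(C)C)CC=C | intermediate
5 | methyl 3-bromo-2-methylpropanoate (racemic) | COC(=O)C(C)CBr | starting material
6 | (3-methoxy-2-methyl-3-oxopropyl)zinc bromide | COC(=O)C(C)C[Zn]Br | intermediate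
7 | methyl (5R)-2-methyl-4-oxo-5-(propan-2-yl)oct-7-enoate | COC(=O)C(C)CC(=O)[C@@H](C(C)C)CC=C | intermediate
8 | methyl (4S,5R)-4-hydroxy-2-methyl-5-(propan-2-yl)oct-7-enoate | COC(=O)C(C)C[C@H](O)[C@@H](C(C)C)CC=C | intermediate
9 | (5S)-3-methyl-5-[(3R)-2-methylhex-5-en-3-yl]oxolan-2-one | CC1C[C@H](OC1=O)[C@@H](C(C)C)CC=C | intermediate
10 | (5S,6R)-5-hydroxy-3-methyl-6-(propan-2-yl)non-8-en-2-one | CC(=O)C(C)C[C@H](O)[C@@H](C(C)C)CC=C | intermediate
11 | (5S,6R)-5-[tert-butyl(dimethyl)silyloxy]-3-methyl-6-(propan-2-yl)non-8-en-2-one | CC(=O)C(C)C[C@H](O[Si](C)(C)C(C)(C)C)[C@@H](C(C)C)CC=C | intermediate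
12 | 2-methylidenepropane-1,3-diyl diacetate | CC(=O)OCC(=C)COC(C)=O | starting material
13 | 2-[(3R,4S)-4-[tert-butyl(dimethyl)silyloxy]-6-methyl-7-oxo-3-(propan-2-yl)octylidene]propane-1,3-diyl diacetate | CC(=O)C(C)C[C@H](O[Si](C)(C)C(C)(C)C)[C@@H](C(C)C)CC=C(COC(C)=O)COC(C)=O | intermediate
14 | 2-[(1S,2R,4S,5R)-2-acetyl-4-[tert-butyl(dimethyl)silyloxy]-2-methyl-5-(propan-2-yl)cyclohexyl]prop-2-en-1-yl acetate | CC(=O)[C@]1(C)C[C@H](O[Si](C)(C)C(C)(C)C)[C@@H](C(C)C)C[C@H]1C(=C)COC(C)=O | intermediate
15 | 8α-[tert-butyl(dimethyl)silyloxy]eudesm-4(15)-en-1-one | C=C1CCC(=O)[C@]2(C)C[C@H](O[Si](C)(C)C(C)(C)C)[C@@H](C(C)C)C[C@@H]12 | intermediate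
16 | 8α-[tert-butyl(dimethyl)silyloxy]eudesm-4(15)-en-1β-ol | C=C1CC[C@@H](O)[C@]2(C)C[C@H](O[Si](C)(C)C(C)(C)C)[C@@H](C(C)C)C[C@@H]12 | intermediate
17 | 8α-[tert-butyl(dimethyl)silyloxy]eudesm-4(15)-ene-1β,3α-diol | C=C1[C@H](O)C[C@@H](O)[C@]2(C)C[C@H](O[Si](C)(C)C(C)(C)C)[C@@H](C(C)C)C[C@@H]12 | intermediate
18 | (E)-caffeic acid | OC(=O)/C=C/c1ccc(O)c(O)c1 | starting material
19 | tert-butyl(dimethyl)silyl (2E)-3-{3,4-bis[tert-butyl(dimethyl)silyloxy]phenyl}prop-2-enoate | CC(C)(C)[Si](C)(C)OC(=O)/C=C/c1ccc(O[Si](C)(C)C(C)(C)C)c(O[Si](C)(C)C(C)(C)C)c1 | intermediate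
20 | (2E)-3-{3,4-bis[tert-butyl(dimethyl)silyloxy]phenyl}prop-2-enoic acid | OC(=O)/C=C/c1ccc(O[Si](C)(C)C(C)(C)C)c(O[Si](C)(C)C(C)(C)C)c1 | intermediate
21 | 8α-[tert-butyl(dimethyl)silyloxy]-1β-hydroxyeudesm-4(15)-en-3β-yl (2E)-3-{3,4-bis[tert-butyl(dimethyl)silyloxy]phenyl}prop-2-enoate | C=C1[C@@H](OC(=O)/C=C/c2ccc(O[Si](C)(C)C(C)(C)C)c(O[Si](C)(C)C(C)(C)C)c2)C[C@@H](O)[C@]2(C)C[C@H](O[Si](C)(C)C(C)(C)C)[C@@H](C(C)C)C[C@@H]12 | intermediate
22 | 1β,8α-dihydroxyeudesm-4(15)-en-3β-yl (2E)-3-(3,4-dihydroxyphenyl)prop-2-enoate | C=C1[C@@H](OC(=O)/C=C/c2ccc(O)c(O)c2)C[C@@H](O)[C@]2(C)C[C@H](O)[C@@H](C(C)C)C[C@@H]12 | target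

Total step count: 13. Longest linear sequence: 12 steps (steps 1–10, 12 and 13; step 11 is a one-step side branch).

**Steps most likely to fail**

Step 8. What may go wrong: enolisation toward C2 with intermolecular allylation and oligomerisation, loss of the π-allyl intermediate by elimination to a diene, or poor facial control in the first ring closure that leads to cis-fused material. The fallback builds the two rings one bond at a time and brings C3 in already oxygenated; it sets out from 11 and comes back at 21. Cross-metathesis of 11 with acrolein (second-generation Hoveyda–Grubbs catalyst) should give the (E)-enal F1. Catalytic KOt-Bu in t-BuOH/THF then effects the 6-exo Michael addition of the C10 enolate to give the cyclohexyl acetaldehyde F2. Amine-catalysed α-methylenation (aqueous formaldehyde, pyrrolidine/propionic acid) converts this into the 2-substituted acrolein F3. A reversible intramolecular aldol reaction of the methyl ketone (catalytic KOt-Bu, 0 °C) closes ring A to the equatorial 3β-hydroxy ketone F4. Steglich esterification with 20 (DCC, DMAP) gives the keto ester F5, and Luche reduction (NaBH4, CeCl3·7H2O, −78 °C) of the C1 ketone delivers 21.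

Step 10. What may go wrong: poor facial selectivity of oxygen delivery at C3 and partial over-oxidation to the enone. The fallback makes the step stereoconvergent and replaces inversion by retention; it sets out from 16 and comes back at 21. The crude allylic oxidation product (both C3 epimers and any enone) is oxidised with MnO2 to the single enone F6. Luche reduction (axial hydride attack) gives the equatorial 1β,3β-diol F7, and Steglich esterification with one equivalent of 20 acylates the less hindered allylic 3β-hydroxyl to give 21.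

Step 12. What may go wrong: sluggish activation of the axial alcohol, capture of the activated intermediate at C15 with allylic transposition, or elimination to a diene. The fallback separates activation from displacement; it sets out from 17 and comes back at 21. Selective sulfonylation of the allylic hydroxyl (MsCl, Et3N, −20 °C) gives the 3α-mesylate F8, which is displaced with inversion by the caesium salt of 20 (Cs2CO3, 18-crown-6, toluene/DMF) to give 21.

**Further compounds**
F1 | step 8 | (2E,5R,6S)-6-[tert-butyl(dimethyl)silyloxy]-8-methyl-9-oxo-5-(propan-2-yl)dec-2-enal | CC(=O)C(C)C[C@H](O[Si](C)(C)C(C)(C)C)[C@@H](C(C)C)C/C=C/C=O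
F2 | step 8 | 2-[(1S,2R,4S,5R)-2-acetyl-4-[tert-butyl(dimethyl)silyloxy]-2-methyl-5-(propan-2-yl)cyclohexyl]acetaldehyde | CC(=O)[C@]1(C)C[C@H](O[Si](C)(C)C(C)(C)C)[C@@H](C(C)C)C[C@H]1CC=O
F3 | step 8 | 2-[(1S,2R,4S,5R)-2-acetyl-4-[tert-butyl(dimethyl)silyloxy]-2-methyl-5-(propan-2-yl)cyclohexyl]prop-2-enal | CC(=O)[C@]1(C)C[C@H](O[Si](C)(C)C(C)(C)C)[C@@H](C(C)C)C[C@H]1C(=C)C=O
F4 | step 8 | 8α-[tert-butyl(dimethyl)silyloxy]-3β-hydroxyeudesm-4(15)-en-1-one | C=C1[C@@H](O)CC(=O)[C@]2(C)C[C@H](O[Si](C)(C)C(C)(C)C)[C@@H](C(C)C)C[C@@H]12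
F5 | step 8 | 8α-[tert-butyl(dimethyl)silyloxy]-1-oxoeudesm-4(15)-en-3β-yl (2E)-3-{3,4-bis[tert-butyl(dimethyl)silyloxy]phenyl}prop-2-enoate | C=C1[C@@H](OC(=O)/C=C/c2ccc(O[Si](C)(C)C(C)(C)C)c(O[Si](C)(C)C(C)(C)C)c2)CC(=O)[C@]2(C)C[C@H](O[Si](C)(C)C(C)(C)C)[C@@H](C(C)C)C[C@@H]12
F6 | step 10 | 8α-[tert-butyl(dimethyl)silyloxy]-1β-hydroxyeudesm-4(15)-en-3-one | C=C1C(=O)C[C@@H](O)[C@]2(C)C[C@H](O[Si](C)(C)C(C)(C)C)[C@@H](C(C)C)C[C@@H]12
F7 | step 10 | 8α-[tert-butyl(dimethyl)silyloxy]eudesm-4(15)-ene-1β,3β-diol | C=C1[C@@H](O)C[C@@H](O)[C@]2(C)C[C@H](O[Si](C)(C)C(C)(C)C)[C@@H](C(C)C)C[C@@H]12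
F8 | step 12 | 8α-[tert-butyl(dimethyl)silyloxy]-1β-hydroxyeudesm-4(15)-en-3α-yl methanesulfonate | C=C1[C@H](OS(C)(=O)=O)C[C@@H](O)[C@]2(C)C[C@H](O[Si](C)(C)C(C)(C)C)[C@@H](C(C)C)C[C@@H]12
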